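**Plan**

1. Retrosynthesis: the E-alkene of the side chain is cut first (Julia–Kocienski) and the ring carbinol goes back to a ketone. Then both bonds of the quaternary pyran carbon Cq (to the ring oxygen and to the neighbouring ring-fusion CH, Cf) are cut together. This contracts the dihydropyran to a 2,5-dihydrofuran and opens the carbocycle of the 2-oxabicyclo[2.2.2]octane, leaving a spiro 3-diazo-dihydropyran-2,4-dione on a cyclopentane that carries the dihydrofuran.
2. Enabling feature: Cq bears the pyran oxygen and lies between the lactone C=O and the carbinol carbon, so it is the central carbon of a 1,3-dicarbonyl unit and can be a carbene carbon. The pyran without Cq is a 2,5-dihydrofuran whose O–Cf bond is allylic, and the lactone ring already holds Cq above Cf.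
3. Forward order: cyclopentanone side chain (reductive aldol), bis-allyl ether (palladium allylic etherification), 2,5-dihydrofuran (RCM), spiro β-keto lactone (acetoacetate dianion), diazo lactone, key step (closes the carbocycle and expands the five-membered ether to the dihydropyran), ketone reduction, side chain.
4. Stereochemistry: the silyloxy centre comes from (S)-4-silyloxycyclopentenone and directs the aldol (2,4-trans, syn). The ether centre is set by the chiral palladium ligand, the spiro centre by attack anti to the neighbouring substituent, Cq and the ring fusion by the key step (lactone template, retention at Cf), the carbinol by hydride attack from the lactone side, and the E-alkene by the Julia–Kocienski reaction.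

Key step: step 8

Assumption: epoxide 7 is used as the racemate, and the (R,R)-ligand in step 3 is taken to give the (2S)-ether by analogy with additions to butadiene monoepoxide; the enantiomeric ligand would be used if the sense is the reverse.

**Step 1**
Reactants: 1 (4S)-4-[(tert-butyldimethylsilyl)oxy]cyclopent-2-en-1-one; 2 acrolein
Product: 5 (2S,4R)-4-[(tert-butyldimethylsilyl)oxy]-2-[(1R)-1-hydroxyprop-2-en-1-yl]cyclopentan-1-one, via lithium enolate 3 (not isolated), via titanium enolate 4 (not isolated)
Conditions: LiBH(s-Bu)3, THF, −78 °C; ClTi(Oi-Pr)3, −78 to −40 °C; 2, −78 °C; aq NH4Cl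
Reagents that add atoms: none
Why: Conjugate reduction gives the regiodefined enolate, and the aldol addition of its titanium triisopropoxide enolate to acrolein (reductive aldol) should be syn-selective and occur on the ring face anti to the silyloxy group, which sets the 2,4-trans relationship and the (1R) carbinol centre.

**Step 2**
Reactants: 6 methacrolein
Product: 7 rac-2-(prop-1-en-2-yl)oxirane
Conditions: Me3S+ I−, n-BuLi, THF, −10 °C to rt; distillation
Reagents that add atoms: trimethylsulfonium iodide, C[S+](C)C.[I-]
Why: Corey–Chaykovsky epoxidation, in which the sulfonium methylide adds 1,2 to the enal and closes the oxirane; the racemate is wanted.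

**Step 3**
Reactants: 5 (aldol product); 7 rac-2-(prop-1-en-2-yl)oxirane
Product: 8 (2S,4R)-4-[(tert-butyldimethylsilyl)oxy]-2-[(1R)-1-{[(2S)-1-hydroxy-3-methylbut-3-en-2-yl]oxy}prop-2-en-1-yl]cyclopentan-1-one
Conditions: Pd2(dba)3·CHCl3 (1 mol %), (1R,2R)-N,N′-bis[2-(diphenylphosphino)-1-naphthoyl]cyclohexane-1,2-diamine (3 mol %), Et3B (1 mol %), CH2Cl2, rt
Reagents that add atoms: none
Why: Palladium-catalysed dynamic kinetic asymmetric allylic etherification of a vinyl epoxide (Tsuji–Trost type), in which the π-allyl complexes from both epoxide enantiomers interconvert and the borate delivers the alcohol to the internal allyl carbon, so the ligand should set the (2S) ether centre.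

**Step 4**
Reactants: 8 (primary alcohol)
Product: 9 (2S,4R)-4-[(tert-butyldimethylsilyl)oxy]-2-[(1R)-1-({(2S)-1-[(tert-butyldimethylsilyl)oxy]-3-methylbut-3-en-2-yl}oxy)prop-2-en-1-yl]cyclopentan-1-one
Conditions: TBSCl, imidazole, DMF, 0 °C to rt
Reagents that add atoms: tert-butyldimethylsilyl chloride, CC(C)(C)[Si](C)(C)Cl
Why: Standard silylation of the primary alcohol, which must not meet the carbene of step 8.

**Step 5**
Reactants: 9 (bis-allyl ether)
Product: 10 (2S,4R)-4-[(tert-butyldimethylsilyl)oxy]-2-[(2R,5S)-5-{[(tert-butyldimethylsilyl)oxy]methyl}-4-methyl-2,5-dihydrofuran-2-yl]cyclopentan-1-one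
Conditions: second-generation Grubbs catalyst (5 mol %), 1,4-benzoquinone (10 mol %), CH2Cl2, 40 °C
Reagents that add atoms: none
Why: Ring-closing metathesis of the isopropenyl and vinyl groups should give the trisubstituted 2,5-dihydrofuran; no stereocentre is touched, so the 2,5-cis relationship follows from steps 1 and 3.

**Step 6**
Reactants: 10 (dihydrofuranyl cyclopentanone); 11 methyl acetoacetate
Product: 13 (1S,3R,5R)-3-[(tert-butyldimethylsilyl)oxy]-1-[(2R,5S)-5-{[(tert-butyldimethylsilyl)oxy]methyl}-4-methyl-2,5-dihydrofuran-2-yl]-6-oxaspiro[4.5]decane-7,9-dione, via hydroxy keto ester 12 (not isolated)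
Conditions: 11, NaH then n-BuLi, THF, 0 °C; 10, −78 °C; then 0.5 M NaOH, MeOH, 0 °C to rt; 1 M HCl to pH 3
Reagents that add atoms: none
Why: Aldol addition of the acetoacetate dianion through its terminal carbon and lactonisation of the δ-hydroxy β-keto ester; the nucleophile should add to the cyclopentanone anti to the adjacent dihydrofuranyl group, which puts the tertiary oxygen cis to that group at the spiro centre.

**Step 7**
Reactants: 13 (spiro β-keto lactone)
Product: 14 (1S,3R,5R)-3-[(tert-butyldimethylsilyl)oxy]-1-[(2R,5S)-5-{[(tert-butyldimethylsilyl)oxy]methyl}-4-methyl-2,5-dihydrofuran-2-yl]-8-diazo-6-oxaspiro[4.5]decane-7,9-dione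
Conditions: 4-acetamidobenzenesulfonyl azide, Et3N, MeCN, 0 °C to rt
Reagents that add atoms: 4-acetamidobenzenesulfonyl azide, CC(=O)Nc1ccc(cc1)S(=O)(=O)N=[N+]=[N-]
Why: Regitz diazo transfer to the acidic carbon between the two carbonyl groups; no stereocentre is formed.

**Step 8**
Reactants: 14 (diazo lactone)
Product: 16 tetracyclic keto lactone bis(TBS ether), via oxonium ylide 15 (not isolated)
Conditions: Cu(hfacac)2 (10 mol %), ClCH2CH2Cl, 80 °C, slow addition of 14 (final 0.005 M)
Reagents that add atoms: none
Why: Proposed new method: Cu(hfacac)2 converts 14 into a catalyst-bound carbene at the carbon between the two carbonyl groups; the dihydrofuran oxygen, held above this carbon by the spiro lactone, adds to it to give the bridged oxonium ylide 15, which undergoes a Stevens 1,2-shift (homolysis of the allylic O–CH bond and in-cage recombination at the former carbene carbon). The closest known reaction type is the copper- or rhodium-catalysed generation of bicyclic oxonium ylides from diazo carbonyl compounds tethered to cyclic ethers and their 1,2-shift with ring expansion (oxetane to tetrahydrofuran, cyclic acetal to bridged ether); a 2,5-dihydrofuran that migrates within a ylide at a lactone bridgehead has not been shown. Two rings close: the six-membered carbocycle by contraction of the seven-membered ylide ring, which with the lactone already in place gives the 2-oxabicyclo[2.2.2]octane, and the 3,6-dihydro-2H-pyran by expansion of the five-membered ether by the new quaternary carbon. The quaternary centre can form only on the lactone face that carries the cyclopentane CH, so the spiro centre fixes its configuration, and the migrating CH keeps its configuration because the new C–C bond forms on the face the oxygen leaves. The step needs ylide formation to outrun C–H insertion and cyclopropanation of the ring alkene (copper catalyst, slow addition) and needs the O–CH(cyclopentyl) bond to migrate and not the O–CH(CH2OTBS) bond: the former lies in the bridge antiperiplanar to the carbanion lobe and its cleavage relieves the seven-membered rings, whereas the latter is exocyclic and gauche, and the saturated CH2OTBS group opens no 2,3-shift.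

**Step 9**
Reactants: 16 (keto lactone)
Product: 17 tetracyclic hydroxy lactone bis(TBS ether)
Conditions: NaBH4, CeCl3·7H2O, MeOH–THF, −78 °C
Reagents that add atoms: none
Why: Luche reduction, in which hydride should add from the side of the lactone bridge (no hydrogen atoms point at the ketone from there, whereas the carbocyclic bridge presents two C–H bonds), giving the (R) carbinol, while the cold, weakly basic medium avoids β-elimination of the lactone oxygen.

**Step 10**
Reactants: 17 (bis-silyl ether)
Product: 18 tetracyclic diol mono(TBS ether)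
Conditions: HF·pyridine, pyridine, THF, 0 °C
Reagents that add atoms: none
Why: Buffered HF·pyridine should cleave the primary silyl ether faster than the secondary one on the cyclopentane (steric discrimination).

**Step 11**
Reactants: 18 (primary alcohol)
Product: 19 tetracyclic hydroxy aldehyde
Conditions: TEMPO (10 mol %), PhI(OAc)2, CH2Cl2, rt
Reagents that add atoms: none
Why: Oxoammonium (TEMPO) oxidation is selective for the primary alcohol over the hindered secondary ring alcohol and is non-basic, so the α-alkoxy aldehyde centre should stay intact.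

**Step 12**
Reactants: 20 1-phenyl-1H-tetrazole-5-thiol; 21 1-bromooctane
Product: 22 5-(octylsulfanyl)-1-phenyl-1H-tetrazole
Conditions: K2CO3, acetone, 56 °C
Reagents that add atoms: none
Why: S-alkylation of the thiolate with the primary bromide (SN2).

**Step 13**
Reactants: 22 (sulfide)
Product: 23 5-(octane-1-sulfonyl)-1-phenyl-1H-tetrazole
Conditions: 30% H2O2, (NH4)6Mo7O24·4H2O (10 mol %), EtOH, rt
Reagents that add atoms: hydrogen peroxide, OO
Why: Molybdate-catalysed oxidation of the sulfide to the sulfone, the usual route to Julia–Kocienski reagents.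

**Step 14**
Reactants: 19 (aldehyde); 23 (sulfone)
Product: 24 target cyclopentyl TBS ether
Conditions: 23, KN(SiMe3)2 (2.2 equiv), DME, −78 °C; then 19, −78 °C to rt
Reagents that add atoms: none
Why: Julia–Kocienski olefination, in which the metalated phenyltetrazolyl sulfone adds to the aldehyde and the Smiles rearrangement–elimination should give the E-alkene; the cold pre-formed anion limits epimerisation next to the ring oxygen.

**Step 15**
Reactants: 24 (silyl ether)
Product: 25 CNP0127096.1 (target)
Conditions: HF·pyridine, THF, 0 °C to rt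
Reagents that add atoms: none
Why: Acidic fluoride desilylation frees the cyclopentanol without touching the lactone or the alkenes.

**Compound list**

1 | (4S)-4-[(tert-butyldimethylsilyl)oxy]cyclopent-2-en-1-one | O=C1C[C@H](O[Si](C)(C)C(C)(C)C)C=C1 | starting material
2 | acrolein (prop-2-enal) | C=CC=O | starting material
3 | lithium (4R)-4-[(tert-butyldimethylsilyl)oxy]cyclopent-1-en-1-olate | [Li]OC1=CC[C@@H](O[Si](C)(C)C(C)(C)C)C1 | intermediate (not isolated)
4 | tri(propan-2-yloxy)titanium (4R)-4-[(tert-butyldimethylsilyl)oxy]cyclopent-1-en-1-olate | CC(C)O[Ti](OC(C)C)(OC(C)C)OC1=CC[C@@H](O[Si](C)(C)C(C)(C)C)C1 | intermediate (not isolated)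
5 | (2S,4R)-4-[(tert-butyldimethylsilyl)oxy]-2-[(1R)-1-hydroxyprop-2-en-1-yl]cyclopentan-1-one | O[C@H](C=C)[C@@H]1C[C@@H](O[Si](C)(C)C(C)(C)C)CC1=O | intermediate
6 | methacrolein (2-methylprop-2-enal) | CC(=C)C=O | starting material
7 | rac-2-(prop-1-en-2-yl)oxirane | CC(=C)C1CO1 | intermediate
8 | (2S,4R)-4-[(tert-butyldimethylsilyl)oxy]-2-[(1R)-1-{[(2S)-1-hydroxy-3-methylbut-3-en-2-yl]oxy}prop-2-en-1-yl]cyclopentan-1-one | OC[C@H](C(C)=C)O[C@H](C=C)[C@@H]1C[C@@H](O[Si](C)(C)C(C)(C)C)CC1=O | intermediate
9 | (2S,4R)-4-[(tert-butyldimethylsilyl)oxy]-2-[(1R)-1-({(2S)-1-[(tert-butyldimethylsilyl)oxy]-3-methylbut-3-en-2-yl}oxy)prop-2-en-1-yl]cyclopentan-1-one | CC(C)(C)[Si](C)(C)OC[C@H](C(C)=C)O[C@H](C=C)[C@@H]1C[C@@H](O[Si](C)(C)C(C)(C)C)CC1=O | intermediate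
10 | (2S,4R)-4-[(tert-butyldimethylsilyl)oxy]-2-[(2R,5S)-5-{[(tert-butyldimethylsilyl)oxy]methyl}-4-methyl-2,5-dihydrofuran-2-yl]cyclopentan-1-one (2,5-cis-dihydrofuran) | CC(C)(C)[Si](C)(C)OC[C@H]1O[C@@H]([C@@H]2C[C@@H](O[Si](C)(C)C(C)(C)C)CC2=O)C=C1C | intermediate
11 | methyl acetoacetate | COC(=O)CC(C)=O | starting material
12 | δ-hydroxy β-keto methyl ester (open form of 13; tertiary alcohol on the cyclopentane) | CC(C)(C)[Si](C)(C)OC[C@H]1O[C@@H]([C@@H]2C[C@@H](O[Si](C)(C)C(C)(C)C)C[C@@]2(O)CC(=O)CC(=O)OC)C=C1C | intermediate (not isolated)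
13 | (1S,3R,5R)-3-[(tert-butyldimethylsilyl)oxy]-1-[(2R,5S)-5-{[(tert-butyldimethylsilyl)oxy]methyl}-4-methyl-2,5-dihydrofuran-2-yl]-6-oxaspiro[4.5]decane-7,9-dione | CC(C)(C)[Si](C)(C)OC[C@H]1O[C@@H]([C@@H]2C[C@@H](O[Si](C)(C)C(C)(C)C)C[C@]23OC(=O)CC(=O)C3)C=C1C | intermediate
14 | 8-diazo derivative of 13 | CC(C)(C)[Si](C)(C)OC[C@H]1O[C@@H]([C@@H]2C[C@@H](O[Si](C)(C)C(C)(C)C)C[C@]23OC(=O)C(=[N+]=[N-])C(=O)C3)C=C1C | intermediate
15 | bridged oxonium ylide (dihydrofuran oxygen bonded to the former diazo carbon) | CC(C)(C)[Si](C)(C)OC[C@H]1[O+]2[C@@H]([C@@H]3C[C@@H](O[Si](C)(C)C(C)(C)C)C[C@]34OC(=O)[C-]2C(=O)C4)C=C1C | intermediate (not isolated)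
16 | tetracyclic keto lactone bis(TBS ether): target skeleton with ring C=O in place of the ring CH–OH, CH2OTBS in place of the nonenyl chain, OTBS on the cyclopentane | CC(C)(C)[Si](C)(C)OC[C@H]1O[C@@]23C(=O)O[C@]4(C[C@H](O[Si](C)(C)C(C)(C)C)C[C@H]4[C@H]2C=C1C)CC3=O | intermediate
17 | tetracyclic hydroxy lactone bis(TBS ether): 16 with the ketone reduced to the (R) alcohol | CC(C)(C)[Si](C)(C)OC[C@H]1O[C@@]23C(=O)O[C@]4(C[C@H](O[Si](C)(C)C(C)(C)C)C[C@H]4[C@H]2C=C1C)C[C@H]3O | intermediate
18 | tetracyclic diol mono(TBS ether): 17 with free CH2OH | OC[C@H]1O[C@@]23C(=O)O[C@]4(C[C@H](O[Si](C)(C)C(C)(C)C)C[C@H]4[C@H]2C=C1C)C[C@H]3O | intermediate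
19 | tetracyclic hydroxy aldehyde: 18 with CHO in place of CH2OH | O=C[C@H]1O[C@@]23C(=O)O[C@]4(C[C@H](O[Si](C)(C)C(C)(C)C)C[C@H]4[C@H]2C=C1C)C[C@H]3O | intermediate
20 | 1-phenyl-1H-tetrazole-5-thiol | SC1=NN=NN1C1=CC=CC=C1 | starting material
21 | 1-bromooctane | CCCCCCCCBr | starting material
22 | 5-(octylsulfanyl)-1-phenyl-1H-tetrazole | CCCCCCCCSC1=NN=NN1C1=CC=CC=C1 | intermediate
23 | 5-(octane-1-sulfonyl)-1-phenyl-1H-tetrazole | CCCCCCCCS(=O)(=O)C1=NN=NN1C1=CC=CC=C1 | intermediate
24 | target with the cyclopentanol as its TBS ether | CCCCCCC/C=C/[C@H]1O[C@@]23C(=O)O[C@]4(C[C@H](O[Si](C)(C)C(C)(C)C)C[C@H]4[C@H]2C=C1C)C[C@H]3O | intermediate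
25 | CNP0127096.1 | CCCCCCC/C=C/[C@H]1O[C@@]23C(=O)O[C@]4(C[C@H](O)C[C@H]4[C@H]2C=C1C)C[C@H]3O | target

**Totals and risks**

Total step count: 15. Longest linear sequence: 12 (steps 1, 3–11, 14, 15).

Steps most likely to fail:

1. Step 8. The ylide at the lactone bridgehead cannot be stabilised as an enolate, so its formation may lose to C–H insertion or to cyclopropanation of the ring alkene, or the exocyclic O–C bond may migrate instead.
Fallback (known reaction types; sets out from 5, returns at 16): silylation of 5 with TESCl and imidazole gives the triethylsilyl ether F1. Addition of the dianion of 11 gives the hydroxy keto ester F2, which is lactonised as in step 6 to the spiro β-keto lactone F3, and diazo transfer as in step 7 gives the diazo lactone F4. In parallel, hydrolytic kinetic resolution of 7 with (salen)Co(OAc) and 0.5 equiv of water gives (S)-3-methylbut-3-ene-1,2-diol F5, and TBSCl with imidazole silylates its primary hydroxyl to the (S)-allylic alcohol F6. Rh2(OAc)4-catalysed O–H insertion of F4 into F6 puts the ether oxygen on the future quaternary carbon (α-alkoxy β-keto lactone F7). PPTS in methanol removes the triethylsilyl group to give the allylic alcohol F8. Pd(PPh3)4 with Et3B then closes the carbocycle by direct intramolecular Tsuji–Trost alkylation of the boron-activated allylic alcohol by the α-alkoxy β-dicarbonyl carbon (net retention at the allylic carbon), giving the bicyclic lactone F9 with vinyl and isopropenyl groups. Ring-closing metathesis with the second-generation Grubbs catalyst closes the dihydropyran and gives 16.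

2. Step 3. Addition of the hindered secondary alcohol to the π-allyl intermediate may be slow, may give the linear ether, or may show poor catalyst control of the new ether centre.
Fallback (sets out from 5 and 7, returns at 8): 7 is resolved by hydrolytic kinetic resolution with (salen)Co(OAc) and 0.55 equiv of water, and the recovered (R)-2-(prop-1-en-2-yl)oxirane F10 is opened by 5 at its allylic carbon with inversion under BF3·OEt2 catalysis (CH2Cl2, −30 °C). A substrate-controlled SN2-type opening thus replaces the catalyst-controlled palladium process and gives 8.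

3. Step 1. The closed transition state of the titanium enolate may give poor syn selectivity or poor facial selectivity with the small aldehyde.
Fallback (sets out from 1, returns at 5): conjugate reduction of 1 with LiBH(s-Bu)3 and trapping with TMSCl gives the trimethylsilyl enol ether F11. It is then added to 2 with catalytic tris(dimethylamino)sulfonium difluorotrimethylsilicate at −78 °C; this fluoride-mediated Mukaiyama aldol of the naked enolate goes through an open transition state that is syn-selective irrespective of enolate geometry, and work-up gives 5.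

**Further compounds**

F1 | step 8 | (2S,4R)-4-[(tert-butyldimethylsilyl)oxy]-2-[(1R)-1-[(triethylsilyl)oxy]prop-2-en-1-yl]cyclopentan-1-one | CC[Si](CC)(CC)O[C@H](C=C)[C@@H]1C[C@@H](O[Si](C)(C)C(C)(C)C)CC1=O
F2 | step 8 | δ-hydroxy β-keto methyl ester from F1 (not isolated) | CC[Si](CC)(CC)O[C@H](C=C)[C@@H]1C[C@@H](O[Si](C)(C)C(C)(C)C)C[C@@]1(O)CC(=O)CC(=O)OC
F3 | step 8 | spiro β-keto lactone with the 1-[(triethylsilyl)oxy]allyl side chain | CC[Si](CC)(CC)O[C@H](C=C)[C@@H]1C[C@@H](O[Si](C)(C)C(C)(C)C)C[C@]12OC(=O)CC(=O)C2
F4 | step 8 | diazo derivative of F3 | CC[Si](CC)(CC)O[C@H](C=C)[C@@H]1C[C@@H](O[Si](C)(C)C(C)(C)C)C[C@]12OC(=O)C(=[N+]=[N-])C(=O)C2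
F5 | step 8 | (S)-3-methylbut-3-ene-1,2-diol | OC[C@@H](O)C(C)=C
F6 | step 8 | (2S)-1-[(tert-butyldimethylsilyl)oxy]-3-methylbut-3-en-2-ol | CC(C)(C)[Si](C)(C)OC[C@H](C(C)=C)O
F7 | step 8 | α-alkoxy β-keto lactone from O–H insertion of F4 into F6 | CC[Si](CC)(CC)O[C@H](C=C)[C@@H]1C[C@@H](O[Si](C)(C)C(C)(C)C)C[C@]12OC(=O)C(O[C@H](CO[Si](C)(C)C(C)(C)C)C(C)=C)C(=O)C2
F8 | step 8 | F7 with the free allylic alcohol | O[C@H](C=C)[C@@H]1C[C@@H](O[Si](C)(C)C(C)(C)C)C[C@]12OC(=O)C(O[C@H](CO[Si](C)(C)C(C)(C)C)C(C)=C)C(=O)C2
F9 | step 8 | bicyclic keto lactone with vinyl and isopropenyl groups (seco-16, dihydropyran open at its C=C) | CC(C)(C)[Si](C)(C)OC[C@H](C(C)=C)O[C@@]12C(=O)O[C@]3(C[C@H](O[Si](C)(C)C(C)(C)C)C[C@H]3[C@H]1C=C)CC2=O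
F10 | step 3 | (R)-2-(prop-1-en-2-yl)oxirane | CC(=C)[C@@H]1CO1
F11 | step 1 | (4R)-4-[(tert-butyldimethylsilyl)oxy]-1-[(trimethylsilyl)oxy]cyclopent-1-ene | C[Si](C)(C)OC1=CC[C@@H](O[Si](C)(C)C(C)(C)C)C1
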